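Ring atoms are numbered C1 (CH2SO2Me), C2 and C3 (Br), C4 and C5 (OH), C6 (H). The retrosynthesis cuts the benzylic C–S bond (sulfinate plus benzyl bromide) and then both aryl C–Br bonds at once.
Enabling feature: the bromines sit on the neighbouring carbons C2 and C3, held between benzylic C1 and the oxygen-bearing C4/C5. C2–C3 can therefore be an aryne triple bond, and C3, C4, C5 are the three contiguous oxygens of methyl gallate, the C3 oxygen being spent as the triflate leaving group.
Forward order: the gallate benzene ring is kept throughout and the 1,3-dioxole (acetonide) ring is closed first on the C4/C5 oxygens. The C3 oxygen, as a carbamate, steers silicon to C2 and is then converted into the triflate, and the aryne is dibrominated. The benzylic carbon is then unmasked, brominated and joined to sulfur, and the dioxole ring is opened last.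
Stereochemistry: the target has no stereocentre; the only one on the way is the racemic acetal carbon of a temporary THP ether.

Key step: step 8

Remark on the chemistry: the benzylic oxygen is carried as a THP ether, because this acetal can be removed with a mild acid that leaves the catechol ketal intact; every THP-bearing compound is a racemate.

Step 1
Reactants: 1 methyl gallate (methyl 3,4,5-trihydroxybenzoate)
Product: 2 methyl 7-hydroxy-2,2-dimethyl-1,3-benzodioxole-5-carboxylate
Conditions: Me2C(OMe)2, p-TsOH (cat.), toluene, reflux, MeOH removed over 4 Å molecular sieves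
Reagents that add atoms: 2,2-dimethoxypropane COC(C)(C)OC
Why: Acid-catalysed transketalisation onto two adjacent phenolic hydroxyls closes the five-membered dioxole (catechol acetonide formation), the two possible vicinal pairs being equivalent by the symmetry of gallate and the lone remaining hydroxyl being unable to form a second ketal.

Step 2
Reactants: 2 methyl 7-hydroxy-2,2-dimethyl-1,3-benzodioxole-5-carboxylate
Product: 3 methyl 7-[(diethylcarbamoyl)oxy]-2,2-dimethyl-1,3-benzodioxole-5-carboxylate
Conditions: ClC(O)NEt2, K2CO3, MeCN, reflux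
Reagents that add atoms: N,N-diethylcarbamoyl chloride CCN(CC)C(=O)Cl
Why: O-Carbamoylation of the potassium phenoxide (acyl substitution at the carbamoyl chloride) installs a strong directing group for ortho-metalation, while the ester and the ketal are inert to K2CO3.

Step 3
Reactants: 3 methyl 7-[(diethylcarbamoyl)oxy]-2,2-dimethyl-1,3-benzodioxole-5-carboxylate
Product: 4 6-(hydroxymethyl)-2,2-dimethyl-1,3-benzodioxol-4-yl N,N-diethylcarbamate
Conditions: i-Bu2AlH (2.5 equiv), CH2Cl2, −78 °C, aqueous tartrate work-up
Reagents that add atoms: none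
Why: Low-temperature ester-to-alcohol reduction with i-Bu2AlH should be chemoselective, because the N,N-diethylcarbamate carbonyl is deactivated by nitrogen donation and shielded by its ethyl groups.

Step 4
Reactants: 4 6-(hydroxymethyl)-2,2-dimethyl-1,3-benzodioxol-4-yl N,N-diethylcarbamate
Product: 5 2,2-dimethyl-6-[(tetrahydro-2H-pyran-2-yloxy)methyl]-1,3-benzodioxol-4-yl N,N-diethylcarbamate (racemic at the THP acetal carbon)
Conditions: 3,4-dihydro-2H-pyran, PPTS (cat.), CH2Cl2, rt
Reagents that add atoms: 3,4-dihydro-2H-pyran C1CCOC=C1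
Why: Acid-catalysed addition of the alcohol to the enol ether (tetrahydropyranyl ether formation) gives an acetal that is stable to organolithiums, hydride and fluoride yet far more acid-labile than the catechol ketal, its new acetal carbon arising as an inconsequential racemate.

Step 5
Reactants: 5 2,2-dimethyl-6-[(tetrahydro-2H-pyran-2-yloxy)methyl]-1,3-benzodioxol-4-yl N,N-diethylcarbamate
Product: 7 2,2-dimethyl-6-[(tetrahydro-2H-pyran-2-yloxy)methyl]-5-(trimethylsilyl)-1,3-benzodioxol-4-yl N,N-diethylcarbamate, via C2 aryllithium 6 (not isolated)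
Conditions: s-BuLi, TMEDA, THF, −78 °C; then Me3SiCl, −78 °C to rt
Reagents that add atoms: chlorotrimethylsilane C[Si](C)(C)Cl; sec-butyllithium [Li]C(C)CC (lithium in intermediate 6 only)
Why: Directed ortho-metalation, in which the carbamate on C3 complexes s-BuLi/TMEDA and delivers it to C2, the only hydrogen-bearing carbon ortho to it (C4 carries the dioxole oxygen) and a site further acidified by the neighbouring CH2O acetal, followed by silylation at −78 °C before the anionic ortho-Fries shift can set in.

Step 6
Reactants: 7 2,2-dimethyl-6-[(tetrahydro-2H-pyran-2-yloxy)methyl]-5-(trimethylsilyl)-1,3-benzodioxol-4-yl N,N-diethylcarbamate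
Product: 8 2,2-dimethyl-6-[(tetrahydro-2H-pyran-2-yloxy)methyl]-5-(trimethylsilyl)-1,3-benzodioxol-4-ol
Conditions: LiAlH4, THF, 0 °C to reflux; H2O/aq. NaOH work-up
Reagents that add atoms: none
Why: Hydride attack on the carbamate carbonyl expels the phenoxide (reductive cleavage of an aryl O-carbamate), and LiAlH4 leaves the aryl–silicon bond, the THP acetal and the ketal untouched.

Step 7
Reactants: 8 2,2-dimethyl-6-[(tetrahydro-2H-pyran-2-yloxy)methyl]-5-(trimethylsilyl)-1,3-benzodioxol-4-ol
Product: 9 2,2-dimethyl-6-[(tetrahydro-2H-pyran-2-yloxy)methyl]-5-(trimethylsilyl)-1,3-benzodioxol-4-yl trifluoromethanesulfonate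
Conditions: PhNTf2, DBU, MeCN, 40 °C
Reagents that add atoms: N-phenylbis(trifluoromethanesulfonimide) O=S(=O)(N(c1ccccc1)S(=O)(=O)C(F)(F)F)C(F)(F)F
Why: Phenol triflation by sulfonyl transfer from the mild donor PhNTf2 to the amidinium phenoxide proceeds without acid, so the THP acetal survives and the adjacent C–Si bond is not cleaved.

Step 8
Reactants: 9 2,2-dimethyl-6-[(tetrahydro-2H-pyran-2-yloxy)methyl]-5-(trimethylsilyl)-1,3-benzodioxol-4-yl trifluoromethanesulfonate
Product: 11 4,5-dibromo-2,2-dimethyl-6-[(tetrahydro-2H-pyran-2-yloxy)methyl]-1,3-benzodioxole, via C2-C3 aryne 10 (not isolated)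
Conditions: CsF (3 equiv), BrCl2C–CCl2Br (2 equiv), Bu4NBr (0.2 equiv), MeCN, rt
Reagents that add atoms: 1,2-dibromo-1,1,2,2-tetrachloroethane BrC(Cl)(Cl)C(Cl)(Cl)Br; tetrabutylammonium bromide CCCC[N+](CCCC)(CCCC)CCCC.[Br-] (catalytic bromide carrier)
Why: Fluoride attacks the silicon on C2 and the developing carbanion expels the triflate from C3, so the C2–C3 aryne 10 is released under neutral conditions at room temperature. Bromide, seeded by Bu4NBr, adds to one aryne carbon and the resulting ortho-bromoaryl anion abstracts a bromonium equivalent from BrCl2C–CCl2Br, which collapses to tetrachloroethene and a fresh bromide that carries the chain, so the C2–Br and C3–Br bonds form in one operation. The closest known reaction type is the vicinal dihalogenation of arynes released from ortho-silylaryl triflates, either by insertion into a halogen–halogen bond or by halide addition followed by halogen transfer from a perhalogenated donor. No ring is closed and no stereocentre is formed. Regioselectivity is not needed because both aryne carbons receive the same atom; the step needs chemoselectivity for aryne capture over electrophilic substitution at C6–H, ipso-bromodesilylation at C2 and protonation of the aryl anion, and this should be secured by a bromine donor that reacts with carbanions but not with arenes, by the deactivating triflate and by keeping the donor in excess.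

Step 9
Reactants: 11 4,5-dibromo-2,2-dimethyl-6-[(tetrahydro-2H-pyran-2-yloxy)methyl]-1,3-benzodioxole
Product: 12 (6,7-dibromo-2,2-dimethyl-1,3-benzodioxol-5-yl)methanol
Conditions: PPTS (cat.), EtOH, 55 °C
Reagents that add atoms: none
Why: Acid-catalysed transacetalisation to ethanol (THP ether alcoholysis) runs at the acidity of PPTS, at which the ketal on the two weakly basic phenolic oxygens should not ionise.

Step 10
Reactants: 12 (6,7-dibromo-2,2-dimethyl-1,3-benzodioxol-5-yl)methanol
Product: 13 4,5-dibromo-6-(bromomethyl)-2,2-dimethyl-1,3-benzodioxole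
Conditions: CBr4, PPh3, CH2Cl2, 0 °C
Reagents that add atoms: tetrabromomethane BrC(Br)(Br)Br
Why: Appel reaction, in which the alkoxyphosphonium salt of the primary benzylic alcohol is displaced by bromide under essentially neutral conditions that leave the ketal and the aryl bromides alone.

Step 11
Reactants: 13 4,5-dibromo-6-(bromomethyl)-2,2-dimethyl-1,3-benzodioxole; 14 sodium methanesulfinate
Product: 15 4,5-dibromo-2,2-dimethyl-6-[(methylsulfonyl)methyl]-1,3-benzodioxole
Conditions: MeSO2Na, DMF, rt to 50 °C
Reagents that add atoms: sodium methanesulfinate (compound 14) CS(=O)[O-].[Na+]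
Why: Sulfinate S-alkylation, an SN2 displacement of the benzylic bromide by the soft sulfur atom of the ambident anion in a dipolar aprotic solvent, gives the sulfone while the aryl bromides are inert to substitution.

Step 12
Reactants: 15 4,5-dibromo-2,2-dimethyl-6-[(methylsulfonyl)methyl]-1,3-benzodioxole
Product: 16 3,4-dibromo-5-[(methylsulfonyl)methyl]benzene-1,2-diol (CNP0131477.0)
Conditions: TFA/H2O (9:1), 40 °C, under N2
Reagents that add atoms: none
Why: Acid-catalysed ketal hydrolysis releases acetone and the free catechol, the sulfone and the aryl bromides being stable to aqueous TFA and air being excluded to protect the diol.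

Compound list
1 | methyl gallate (methyl 3,4,5-trihydroxybenzoate) | COC(=O)c1cc(O)c(O)c(O)c1 | starting material
2 | methyl 7-hydroxy-2,2-dimethyl-1,3-benzodioxole-5-carboxylate | COC(=O)c1cc(O)c2OC(C)(C)Oc2c1 | intermediate
3 | methyl 7-[(diethylcarbamoyl)oxy]-2,2-dimethyl-1,3-benzodioxole-5-carboxylate | COC(=O)c1cc(OC(=O)N(CC)CC)c2OC(C)(C)Oc2c1 | intermediate
4 | 6-(hydroxymethyl)-2,2-dimethyl-1,3-benzodioxol-4-yl N,N-diethylcarbamate | OCc1cc(OC(=O)N(CC)CC)c2OC(C)(C)Oc2c1 | intermediate
5 | 2,2-dimethyl-6-[(tetrahydro-2H-pyran-2-yloxy)methyl]-1,3-benzodioxol-4-yl N,N-diethylcarbamate (racemic) | C1CCOC(C1)OCc1cc(OC(=O)N(CC)CC)c2OC(C)(C)Oc2c1 | intermediate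
6 | [4-[(diethylcarbamoyl)oxy]-2,2-dimethyl-6-[(tetrahydro-2H-pyran-2-yloxy)methyl]-1,3-benzodioxol-5-yl]lithium (racemic) | [Li]c1c(COC2CCCCO2)cc2OC(C)(C)Oc2c1OC(=O)N(CC)CC | intermediate (not isolated)
7 | 2,2-dimethyl-6-[(tetrahydro-2H-pyran-2-yloxy)methyl]-5-(trimethylsilyl)-1,3-benzodioxol-4-yl N,N-diethylcarbamate (racemic) | C[Si](C)(C)c1c(COC2CCCCO2)cc2OC(C)(C)Oc2c1OC(=O)N(CC)CC | intermediate
8 | 2,2-dimethyl-6-[(tetrahydro-2H-pyran-2-yloxy)methyl]-5-(trimethylsilyl)-1,3-benzodioxol-4-ol (racemic) | C[Si](C)(C)c1c(COC2CCCCO2)cc2OC(C)(C)Oc2c1O | intermediate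
9 | 2,2-dimethyl-6-[(tetrahydro-2H-pyran-2-yloxy)methyl]-5-(trimethylsilyl)-1,3-benzodioxol-4-yl trifluoromethanesulfonate (racemic) | C[Si](C)(C)c1c(COC2CCCCO2)cc2OC(C)(C)Oc2c1OS(=O)(=O)C(F)(F)F | intermediate
10 | 4,5-didehydro-2,2-dimethyl-6-[(tetrahydro-2H-pyran-2-yloxy)methyl]-1,3-benzodioxole (C2–C3 aryne, racemic) | C1(COC2CCCCO2)=CC3=C(OC(C)(C)O3)C#C1 | intermediate (not isolated)
11 | 4,5-dibromo-2,2-dimethyl-6-[(tetrahydro-2H-pyran-2-yloxy)methyl]-1,3-benzodioxole (racemic) | Brc1c(Br)c(COC2CCCCO2)cc2OC(C)(C)Oc12 | intermediate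
12 | (6,7-dibromo-2,2-dimethyl-1,3-benzodioxol-5-yl)methanol | OCc1cc2OC(C)(C)Oc2c(Br)c1Br | intermediate
13 | 4,5-dibromo-6-(bromomethyl)-2,2-dimethyl-1,3-benzodioxole | BrCc1cc2OC(C)(C)Oc2c(Br)c1Br | intermediate
14 | sodium methanesulfinate | CS(=O)[O-].[Na+] | starting material
15 | 4,5-dibromo-2,2-dimethyl-6-[(methylsulfonyl)methyl]-1,3-benzodioxole | CS(=O)(=O)Cc1cc2OC(C)(C)Oc2c(Br)c1Br | intermediate
16 | 3,4-dibromo-5-[(methylsulfonyl)methyl]benzene-1,2-diol | CS(=O)(=O)Cc1cc(O)c(O)c(Br)c1Br | target

Total step count: 12. Longest linear sequence: 12 steps, from 1 to 16; sodium methanesulfinate 14 is a purchased partner that enters in step 11.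

Steps most likely to fail

Step 8. The ortho-bromoaryl anion may be protonated by the solvent before bromine transfer (net hydrobromination). Alternatively, fluoride may trigger bromodesilylation at C2 without loss of the triflate, so that the aryne never forms. The fallback sets out from 9 and avoids the aryne. Ruthenium-catalysed triflate-to-bromide exchange ([Cp*Ru(MeCN)3]OTf cat., LiBr, 1,3-dimethyl-2-imidazolidinone, 100 °C) would give 4-bromo-2,2-dimethyl-6-[(tetrahydro-2H-pyran-2-yloxy)methyl]-5-(trimethylsilyl)-1,3-benzodioxole F1. Ipso-bromodesilylation of F1 with N-bromosuccinimide in MeCN would then place the second bromine at C2, a silicon-bearing carbon para to the C5 oxygen, and rejoin the route at 11.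

Step 5. Lithiation may compete at C6, which is ortho to the dioxole oxygen, or the carbamoyl group may migrate to C2 (anionic ortho-Fries) before the silyl chloride reacts at the crowded site. The fallback sets out from 5 and brings silicon to C2 by halogen–lithium exchange instead of deprotonation.
- LiAlH4 in THF would cleave the carbamate to 2,2-dimethyl-6-[(tetrahydro-2H-pyran-2-yloxy)methyl]-1,3-benzodioxol-4-ol F2.
- N-Bromosuccinimide with catalytic i-Pr2NH in CH2Cl2 would brominate the only free ortho carbon of the phenol, C2, to give 5-bromo-2,2-dimethyl-6-[(tetrahydro-2H-pyran-2-yloxy)methyl]-1,3-benzodioxol-4-ol F3.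
- (Me3Si)2NH would convert it into {5-bromo-2,2-dimethyl-6-[(tetrahydro-2H-pyran-2-yloxy)methyl]-1,3-benzodioxol-4-yl}oxy(trimethyl)silane F4.
- n-BuLi in THF, −78 °C to rt, would effect bromine–lithium exchange and the 1,3 O-to-C silyl shift (retro-Brook rearrangement), returning to the route at 8.

Step 12. Ketal cleavage on the electron-poor ring may be slow, and the catechol may degrade oxidatively on prolonged heating in aqueous acid. The fallback sets out from 13 and removes the ketal before the sulfur is introduced. BBr3 in CH2Cl2, −78 to 0 °C, followed by aqueous work-up, would give 3,4-dibromo-5-(bromomethyl)benzene-1,2-diol F5, with the benzylic bromide unaffected. Treatment of F5 with sodium methanesulfinate 14 in DMF at rt would then give the target 16 directly.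

Further compounds
F1 | step 8 | 4-bromo-2,2-dimethyl-6-[(tetrahydro-2H-pyran-2-yloxy)methyl]-5-(trimethylsilyl)-1,3-benzodioxole | C[Si](C)(C)c1c(COC2CCCCO2)cc2OC(C)(C)Oc2c1Br
F2 | step 5 | 2,2-dimethyl-6-[(tetrahydro-2H-pyran-2-yloxy)methyl]-1,3-benzodioxol-4-ol | Oc1cc(COC2CCCCO2)cc2OC(C)(C)Oc12
F3 | step 5 | 5-bromo-2,2-dimethyl-6-[(tetrahydro-2H-pyran-2-yloxy)methyl]-1,3-benzodioxol-4-ol | Oc1c(Br)c(COC2CCCCO2)cc2OC(C)(C)Oc12
F4 | step 5 | {5-bromo-2,2-dimethyl-6-[(tetrahydro-2H-pyran-2-yloxy)methyl]-1,3-benzodioxol-4-yl}oxy(trimethyl)silane | C[Si](C)(C)Oc1c(Br)c(COC2CCCCO2)cc2OC(C)(C)Oc12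
F5 | step 12 | 3,4-dibromo-5-(bromomethyl)benzene-1,2-diol | BrCc1cc(O)c(O)c(Br)c1Br
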